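Slowness is what to look for in this flask, and two steps are to be watched for it: the one in which starting material attacks the target it has helped to make, and the cross step, in which starting material goes to cross product instead of target.

all flasks: starting material 1.5 M; coupling partner 0.700 equiv; second substrate 1.00 equiv; time 1.0 min
- alder: temperature 20 °C
- larch: temperature −10 °C
- elm: temperature −25 °C
- cedar: temperature 5 °C

    starting material + coupling partner → target (k1 = 0.022 /M/s, Ea1 = 48.0 kJ/mol)
    second substrate + coupling partner → second product (k2 = 0.039 /M/s, Ea2 = 59.0 kJ/mol)
    starting material + second substrate → cross product (k3 = 0.0087 /M/s, Ea3 = 67.0 kJ/mol)
    2 coupling partner → homo dimer (k4 = 0.018 /M/s, Ea4 = 39.0 kJ/mol)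
    target ⇌ isomer of the product (K5 = 0.83, k5 = 0.012 /s, Ea5 = 75.0 kJ/mol, ΔH5 = −58.0 kJ/mol)
    starting material + target → side product (k6 = 0.025 /M/s, Ea6 = 45.0 kJ/mol)
    (constants at 5 °C)

- in percentages every species weighs as the starting material in it: one side product counts as two
- for a step with 2 of a species take k times the square, and two of it per event
- the list of constants is for 5 °C, to be carried to other temperatures by the activation energies and enthalpies

* the flask with the highest share of target in all that became target or cross product or isomer of the product or side product ("all alike" if they lie within 1.5 percentage points) (alder / larch / elm / cedar / all alike)
* share of target in all that became target or cross product or isomer of the product or side product, alder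
* share of target in all that became target or cross product or isomer of the product or side product, larch
* share of target in all that became target or cross product or isomer of the product or side product, elm
* share of target in all that became target or cross product or isomer of the product or side product, cedar

Each constant is turned into a time at the charged amounts and carried to the flask's temperature by its activation energy, beginning with alder. The first rung there is the coupling partner, the limiting reagent at 0.700 equiv, whose half-life through its three consuming steps together, at the charged amounts, is 1.73 s. At the start in alder, second substrate uses 2.3 times as much of it as starting material does. Next, target and isomer of the product relax towards each other with a half-life of 2.06 s, slower than the loss of coupling partner but far shorter than the run, so the pair moves together.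

In alder, target then falls with a half-life of 6.83 s, and this time, the half-life of target against side-product formation at the charged c(starting material), is the burn half-life. It is a pseudo-first-order figure, and it lengthens as starting material is used. The cross step takes starting material with a longer half-life, 12.1 s, and even that rung is shorter than the run of 1.0 min. Alder therefore makes its target early, and its burn half-life is shorter than the run.

The same rung reads 18.5 s in cedar, 56.0 s in larch and 194 s in elm. Elm's is the longest and exceeds the run. Ranking the flasks by burn half-life, the reckoning here commits to elm and stops at that order, without percentages.

The forecast also names elm and puts numbers on the shares: 3.5 % for alder, 11 % for cedar, 35 % for larch and 66 % for elm. Its ground is that “warm flasks burn the target away”.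

The simulation puts elm first, with 65.6 % against 34.6 % in larch, 10.1 % in cedar and 4.48 % in alder. In alder at 1.00 min, target is made at 0.232 of the rate at which it is used up, and that flask's burn half-life of 6.83 s is shorter than the run, whereas elm's 194 s is longer. A neighbour of alder charged with 0.60 M has a burn half-life of 17.1 s, beside cedar's 18.5 s, and it ends at 10.9 % against cedar's 10.1 %.

All constants are assumed; the rest is arithmetic.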